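## Analysis of the target

Positions are numbered as in the decahydroquinoline (N1, C2, C3, C4, C4a, C5–C8, C8a; side chain C1′–C8′). Ring A is the piperidine ring and ring B the carbocycle. Open-chain intermediates are described with the same position numbers.

- Target 31 is a cis-fused decahydroquinoline with a methyl at C2, an (E)-oct-2-enoyloxy group at C3 and a 5-hydroxyoctyl chain at C5.
- It has six stereocentres: 2R, 3S, 4aR, 5R, 8aS on the bicycle and 5′R on the chain.
- Read from the SMILES, H2, H4a, H5 and H8a all lie on one face and H3 on the other. The C2 methyl and the C3 oxygen are therefore trans, C2 and C8a are cis across nitrogen, the ring fusion is cis, and the C3 oxygen sits on the face that carries H4a and H5.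
- C5′ is too far from the ring to be controlled by it and has to be brought in with its configuration.
- Sensitive groups are the conjugated enoate (hydride, hydrogenation, deconjugation, conjugate addition), the secondary amine 1,3 to the ester oxygen (acyl shift), and two secondary hydroxyls, of which only one is acylated.
- The hard part is the three contiguous centres C4a, C5 and C8a on a ring B that carries no functional group in the target.
- The strategy rests on one feature: C8a is bonded to N1 and is 1,5-related to C5 through C8–C7–C6, while N1 reaches C4a through C2–C3–C4. A single chain with an amine at C2 and carbonyls at C8a and C5 can thus close ring A at N1=C8a and ring B at C4a=C5.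

## Retrosynthetic reasoning

**31 ⇐ 30 ⇐ 29 ⇐ 27 + 28.** The last two operations only unmask N1 (carbamate in 30) and the C5′ hydroxyl (silyl ether in 29). The ester C–O bond is cut before that, giving alcohol 27 and (E)-oct-2-enoic acid 28. Acylation is placed late because the enoate would not survive the reductions. It needs N1 blocked and the C5′ oxygen still silylated, so the two hydroxyls are told apart by a protecting group installed at the start.

**27 ⇐ 26.** The hydrogens at C4a and C5 are removed to give the tetrasubstituted alkene C4a=C5. This cut is chosen because the C3 hydroxyl lies on the face to which both hydrogens must be added. One directed syn addition therefore sets two centres, and with C8a fixed it also sets the cis ring fusion.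

**26 ⇐ 25 ⇐ 24.** Removing the carbamate and the C8a hydrogen leads to imine N1=C8a, conjugated with C4a=C5. The forward reaction must be a 1,2-reduction that places H8a cis to H2.

**24 ⇐ 20 (through 21, 22, 23).** Cutting N1=C8a and C4a=C5 opens both rings and leaves all eighteen skeletal carbons and the nitrogen in one chain, amino diketone 21. No other pair of cuts removes both rings while keeping every stereocentre that the chain can carry (C2, C3, C5′). In the forward sense ring size dictates the order: nitrogen reaches only C8a in a six-membered ring, and of the two enamines of the resulting imine only the one through C4a reaches the C5 ketone in a six-membered ring. In 20 the nitrogen and the C3 oxygen are tied together as a tert-butoxycarbonyl-protected isopropylidene aminal. This keeps N–H and O–H out of the organometallic step, and acid releases both at once.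

**20 ⇐ 19 (from 18) + 10.** The bond between C4a and the C8a carbonyl is cut. It splits the chain into two halves of similar size, each with its own stereochemical source. The C8a carbonyl enters as thioester 10, which couples with alkylzinc 19 under conditions that leave the C5 ketone alone.

**10 ⇐ 9 ⇐ 8 (from 6) + 7.** C5–C1′ is cut. The five carbons C5, C6, C7, C8, C8a are glutaric anhydride 7. Opening it with Grignard reagent 8 gives keto acid 9, whose two carbonyls are already differentiated.

**6 ⇐ 5 ⇐ 3 ⇐ 2 ⇐ 1.** The side chain is cut at C3′–C4′. Epoxide 1 supplies C4′–C8′ and the 5′R centre, and an allyl unit supplies C1′–C3′. The terminal alkene of 3 is turned into the primary bromide.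

**18 ⇐ 17 ⇐ 15 ⇐ 14 ⇐ 12 ⇐ 11.** The iodide carbon of 18 is C4a. It comes from alcohol 17, made by oxidative cleavage of the terminal alkene of 15. The allyl group of 14 thus delivers C4 and C4a and loses its third carbon; a hydroboration instead would leave the tether one carbon too long for ring A. The C3–C4 bond is formed by reagent-controlled allylation of aldehyde 12, which sets the 2,3-anti amino alcohol. C2 comes from Boc-D-alaninol 11.

## Alternatives that were turned down

**Alternative 1:** Ring A is disconnected at C4–C4a and N1–C2. Enaminone A2, which carries an N-(1-phenylethyl) group of the hand that gives the 2R centre, condenses with enal A3, and the 1-azatriene formed electrocyclises to A1.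
- For: the bicycle is made in one step from very simple partners, and the reaction class is well established for this ring system. In convergence it is stronger than the chosen route.
- Against: A1 holds only C2. C3 is an enol ether carbon and C5 a vinylogous amide carbonyl. Hydrogenation from the face opposite the C2 methyl would set C4a and C8a correctly but would put the C3 oxygen cis to the methyl, whereas 31 needs trans, so C3 must be inverted. The eight-carbon chain, with a separately made C5′ centre, must be attached at a poorly electrophilic C5 carbonyl and C5 then set. The nitrogen auxiliary must also be exchanged.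
- Comparison: the chosen route has every carbon and the C2, C3 and C5′ centres in place before the rings close, and takes C3 from the chiral pool in the correct sense.

**Alternative 2:** Ring A is disconnected at N1–C8a by an aza-Achmatowicz reaction. A peracid opens the furan of carbamate A5 to an ene-dione, which the carbamate nitrogen recloses to A4.
- For: the key step is robust, has no regiochemical ambiguity, and leaves a C3 ketone from which either C3 epimer could be reached. On those points it is stronger.
- Against: the furan carbon that becomes C8a is ring-fused, so A4 has a fully substituted N,O-ketal flanked by the carbamate and the C2 methyl. It must be reduced through an N-acyliminium ion with control at C8a, after which C4=C4a and the C3 ketone still have to be reduced selectively. The C5 centre must already be present in A5 as a single enantiomer at a position that has no simple source.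
- Comparison: the chosen route needs no independent synthesis of the C5 centre, because it arises together with C4a in the directed hydrogenation.

**Alternative 3:** Ring B and ring A are disconnected together at C4a–C8a and C5–C6. Thermolysis of trienyl carbamate A7 would give A6 by an intramolecular Diels–Alder reaction.
- For: three stereocentres (C4a, C5, C8a) are set in one step, against none in the chosen key step. The (Z)-alkene geometry is transferred stereospecifically into the cis relation of H4a and H5. On stereocentres per step it is clearly stronger.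
- Against: the dienophile is an unactivated (Z)-disubstituted alkene, so high temperature is needed. The cis or trans ring fusion depends on an endo/exo preference that the tether does not fix. The N-dienyl carbamate on an α-branched nitrogen and the (Z)-alkene each cost steps. Hydrogenolysis at the end frees N1 and the C3 hydroxyl together, which makes selective O-acylation awkward.
- Comparison: the chosen route gives up simultaneous stereocontrol for mild ring closure and for three later reductions, each steered by a centre already present.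

Key step: step 13

Remark: the secondary triisopropylsilyl ether is assumed to survive brief exposure to trifluoroacetic acid at 0 °C.
Remark: (−)-Ipc2BOMe denotes the antipode of B-methoxydiisopinocampheylborane derived from (+)-α-pinene.

## Route

**Step 1**
Reactants: 1 (R)-1,2-epoxypentane
Product: 2 (R)-oct-7-en-4-ol
Conditions: allylmagnesium bromide, CuI (cat.), THF, −40 → 0 °C; aq. NH4Cl
Reagents that add atoms: allylmagnesium bromide, C=CC[Mg]Br
Why: Copper-catalysed SN2 opening of a terminal epoxide by a Grignard reagent at the unsubstituted carbon; the C–O bond at the stereocentre is untouched, so the R configuration of 1 becomes C5′.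

**Step 2**
Reactants: 2 (R)-oct-7-en-4-ol
Product: 3 (R)-triisopropyl(oct-7-en-4-yloxy)silane
Conditions: i-Pr3SiOTf, 2,6-lutidine, CH2Cl2, 0 °C
Reagents that add atoms: triisopropylsilyl triflate, CC(C)[Si](C(C)C)(C(C)C)OS(=O)(=O)C(F)(F)F
Why: Silylation of a secondary alcohol with a silyl triflate and a hindered base; the bulky silyl ether should survive Grignard formation and the acid of step 13 and fall to fluoride at the end.

**Step 3**
Reactants: 3 (R)-triisopropyl(oct-7-en-4-yloxy)silane
Product: 5 (R)-5-(triisopropylsilyloxy)octan-1-ol, via B-alkyl-9-borabicyclononane 4 (not isolated)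
Conditions: 9-BBN, THF, 0 °C → rt; then NaOH, H2O2, 0 °C → rt
Reagents that add atoms: hydrogen peroxide, OO (9-borabicyclo[3.3.1]nonane, B1C2CCCC1CCC2, puts boron into intermediate 4 only)
Why: Anti-Markovnikov hydroboration of a monosubstituted alkene followed by oxidation of the C–B bond.

**Step 4**
Reactants: 5 (R)-5-(triisopropylsilyloxy)octan-1-ol
Product: 6 (R)-[(8-bromooctan-4-yl)oxy]triisopropylsilane
Conditions: CBr4, PPh3, CH2Cl2, 0 °C
Reagents that add atoms: carbon tetrabromide, BrC(Br)(Br)Br
Why: Appel bromination of a primary alcohol under neutral conditions that leave the silyl ether intact.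

**Step 5**
Reactants: 6 (R)-[(8-bromooctan-4-yl)oxy]triisopropylsilane; 7 glutaric anhydride
Product: 9 (R)-5-oxo-10-(triisopropylsilyloxy)tridecanoic acid, via alkylmagnesium bromide 8 (not isolated)
Conditions: Mg, THF, 40 °C; then added to 7 (excess), THF, −78 → −20 °C; 1 M HCl
Reagents that add atoms: none
Why: Grignard formation and ring-opening acylation by a cyclic anhydride; inverse addition at low temperature to excess anhydride, together with the carboxylate formed, should hold the reaction at mono-addition.

**Step 6**
Reactants: 9 (R)-5-oxo-10-(triisopropylsilyloxy)tridecanoic acid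
Product: 10 S-ethyl (R)-5-oxo-10-(triisopropylsilyloxy)tridecanethioate
Conditions: EtSH, EDC·HCl, DMAP (cat.), CH2Cl2, 0 °C → rt
Reagents that add atoms: ethanethiol, CCS
Why: Carbodiimide (Steglich-type) thioesterification; the ketone does not react.

**Step 7**
Reactants: 11 Boc-D-alaninol, tert-butyl N-[(2R)-1-hydroxypropan-2-yl]carbamate
Product: 12 Boc-D-alaninal, tert-butyl N-[(2R)-1-oxopropan-2-yl]carbamate
Conditions: Dess–Martin periodinane, NaHCO3, CH2Cl2, 0 °C → rt; used crude at once
Reagents that add atoms: none
Why: Dess–Martin oxidation of a primary alcohol under buffered, non-basic conditions, which should leave the α-stereocentre of the amino aldehyde intact.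

**Step 8**
Reactants: 12 Boc-D-alaninal
Product: 14 tert-butyl N-[(2R,3S)-3-hydroxyhex-5-en-2-yl]carbamate, via diisopinocampheylborinate 13 (not isolated)
Conditions: (−)-Ipc2BOMe, allylmagnesium bromide, Et2O, 0 °C → rt; then 12, −78 °C; NaOH, H2O2, 0 °C → rt
Reagents that add atoms: (−)-B-allyldiisopinocampheylborane, C=CCB([C@@H]1C[C@@H]2C[C@@H](C2(C)C)[C@H]1C)[C@@H]1C[C@@H]2C[C@@H](C2(C)C)[C@H]1C
Why: Brown allylboration through a closed chair (Zimmerman–Traxler) transition state; the isopinocampheyl groups from (+)-α-pinene deliver allyl to the Si face of the aldehyde under reagent control, which sets C3 as S, anti to the C2 nitrogen.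

**Step 9**
Reactants: 14 tert-butyl N-[(2R,3S)-3-hydroxyhex-5-en-2-yl]carbamate
Product: 15 tert-butyl (4R,5S)-5-allyl-2,2,4-trimethyl-1,3-oxazolidine-3-carboxylate
Conditions: 2,2-dimethoxypropane, PPTS (cat.), toluene, 80 °C
Reagents that add atoms: 2,2-dimethoxypropane, COC(C)(C)OC
Why: Acid-catalysed transketalisation ties the carbamate N–H and the hydroxyl into an N,O-isopropylidene (cis-4,5-disubstituted oxazolidine), so no acidic hydrogen remains for the organozinc step.

**Step 10**
Reactants: 15 tert-butyl (4R,5S)-5-allyl-2,2,4-trimethyl-1,3-oxazolidine-3-carboxylate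
Product: 17 tert-butyl (4R,5S)-5-(2-hydroxyethyl)-2,2,4-trimethyl-1,3-oxazolidine-3-carboxylate, via secondary ozonide 16 (not isolated)
Conditions: O3, CH2Cl2, −78 °C; then NaBH4, MeOH, −78 → 0 °C
Reagents that add atoms: ozone, [O-][O+]=O
Why: Ozonolysis of a terminal alkene with reductive work-up to the alcohol; it excises the third allyl carbon so that exactly C4 and C4a remain between the carbinol and the future C8a.

**Step 11**
Reactants: 17 tert-butyl (4R,5S)-5-(2-hydroxyethyl)-2,2,4-trimethyl-1,3-oxazolidine-3-carboxylate
Product: 18 tert-butyl (4R,5S)-5-(2-iodoethyl)-2,2,4-trimethyl-1,3-oxazolidine-3-carboxylate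
Conditions: I2, PPh3, imidazole, CH2Cl2, 0 °C → rt
Reagents that add atoms: iodine, II
Why: Appel-type iodination of a primary alcohol; the oxygen γ to the new C–I bond cannot undergo β-elimination in the derived organometallic.

**Step 12**
Reactants: 18 tert-butyl (4R,5S)-5-(2-iodoethyl)-2,2,4-trimethyl-1,3-oxazolidine-3-carboxylate; 10 S-ethyl (R)-5-oxo-10-(triisopropylsilyloxy)tridecanethioate
Product: 20 tert-butyl (4R,5S)-5-[(12R)-3,7-dioxo-12-(triisopropylsilyloxy)pentadecyl]-2,2,4-trimethyl-1,3-oxazolidine-3-carboxylate, via alkylzinc iodide 19 (not isolated)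
Conditions: Zn dust (activated with BrCH2CH2Br, Me3SiCl), THF, 40 °C; then 10, PdCl2(PPh3)2 (5 mol %), toluene, rt
Reagents that add atoms: none
Why: Fukuyama coupling: zerovalent palladium inserts into the acyl–sulfur bond, the alkylzinc transmetalates and reductive elimination gives the ketone; the organozinc adds to neither ketone, so the C4a–C8a bond is formed with both carbonyls of the 1,5-diketone in place.

**Step 13**
Reactants: 20 tert-butyl (4R,5S)-5-[(12R)-3,7-dioxo-12-(triisopropylsilyloxy)pentadecyl]-2,2,4-trimethyl-1,3-oxazolidine-3-carboxylate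
Product: 24 (2R,3S)-2-methyl-5-[(5R)-5-(triisopropylsilyloxy)octyl]-2,3,4,6,7,8-hexahydroquinolin-3-ol, via amino diketone 21 (not isolated), via cyclic imino ketone 22 (not isolated), via aldol adduct 23 (not isolated)
Conditions: CF3CO2H/CH2Cl2 (1:4), H2O (5 equiv), 0 °C → rt; evaporate; then NaOAc/AcOH (pH ≈ 5), degassed EtOH–H2O (9:1), 60 °C, Ar
Reagents that add atoms: none
Why: Acid cleaves the tert-butyl carbamate (loss of 2-methylpropene and CO2) and hydrolyses the N,O-aminal, leaving 21 as its ammonium salt; on buffering, the free amine adds to the only carbonyl within six-ring reach, C8a, and dehydrates to imine 22, closing ring A by a 6-exo-trig attack. Imine 22 equilibrates with its enamines; the endocyclic N1–C8a=C4a tautomer attacks the C5 ketone through C4a in a 6-(enolendo)-exo-trig aldol addition that closes ring B and gives 23, and E1cB loss of the tertiary hydroxyl through C4a–H, which is α to the imine, drains the equilibria into the conjugated 1-azadiene 24. The closest known reaction types are the cyclodehydration of δ-amino ketones to 1-piperideines and the enamine-mediated aldol condensation of 1,5-diketones (the ring-forming half of a Robinson annulation), here with the enamine supplied by the substrate's own nitrogen. No stereocentre is created: the two transient centres of 23 are erased on dehydration, and C2, C3 and C5′ are not enolisable under these conditions, since C2–H lies on the nitrogen side of the imine and C3 is a carbinol carbon. The selectivity needed is enolisation of the imine towards C4a; the other enamine (C8a=C8) could close only a four-membered ring and is unproductive rather than harmful. The competing closures are reversible and feed back into the productive path: Mannich attack of the C5-ketone enol on C8a, hemiketal formation by the C3 hydroxyl at C8a, and attack of N1 on the C5 ketone to a bicyclic bis-enamine that the aqueous buffer hydrolyses again and that degassing protects from irreversible oxidation. The buffer is mild and the temperature moderate because loss of the C3 hydroxyl from 24 would lead on to an aromatic pyridine.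

**Step 14**
Reactants: 24 (2R,3S)-2-methyl-5-[(5R)-5-(triisopropylsilyloxy)octyl]-2,3,4,6,7,8-hexahydroquinolin-3-ol
Product: 25 (2R,3S,8aS)-2-methyl-5-[(5R)-5-(triisopropylsilyloxy)octyl]-1,2,3,4,6,7,8,8a-octahydroquinolin-3-ol
Conditions: NaBH4, CeCl3·7H2O, MeOH, −40 °C
Reagents that add atoms: none
Why: Luche-type 1,2-reduction of a conjugated cyclic imine; hydride should add axially to the half-chair that keeps the C2 methyl pseudo-equatorial, placing H8a cis to H2 (2,6-cis piperidine, 8aS) and leaving C4a=C5.

**Step 15**
Reactants: 25 (2R,3S,8aS)-2-methyl-5-[(5R)-5-(triisopropylsilyloxy)octyl]-1,2,3,4,6,7,8,8a-octahydroquinolin-3-ol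
Product: 26 tert-butyl (2R,3S,8aS)-3-hydroxy-2-methyl-5-[(5R)-5-(triisopropylsilyloxy)octyl]-3,4,6,7,8,8a-hexahydroquinoline-1(2H)-carboxylate
Conditions: Boc2O (excess), MeOH, 45 °C
Reagents that add atoms: di-tert-butyl dicarbonate, CC(C)(C)OC(=O)OC(=O)OC(C)(C)C
Why: Carbamate formation at the secondary amine, which without an acylation catalyst reacts in preference to the secondary hydroxyl; it removes the basic nitrogen that would poison the iridium catalyst and blocks N1 for the esterification.

**Step 16**
Reactants: 26 tert-butyl (2R,3S,8aS)-3-hydroxy-2-methyl-5-[(5R)-5-(triisopropylsilyloxy)octyl]-3,4,6,7,8,8a-hexahydroquinoline-1(2H)-carboxylate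
Product: 27 tert-butyl (2R,3S,4aR,5R,8aS)-3-hydroxy-2-methyl-5-[(5R)-5-(triisopropylsilyloxy)octyl]octahydroquinoline-1(2H)-carboxylate
Conditions: H2 (1 atm, raised to 50 bar if slow), [Ir(cod)(PCy3)(py)]PF6 (10–20 mol %), CH2Cl2, rt
Reagents that add atoms: none
Why: Hydroxyl-directed hydrogenation of a tetrasubstituted alkene by a cationic iridium complex; allylic strain with the carbamate should place the C2 methyl axial and hence the trans C3 hydroxyl axial above C4a, so the bound metal delivers both hydrogens syn to the face of the C3 oxygen, which sets 4aR and 5R and the cis ring fusion.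

**Step 17**
Reactants: 27 tert-butyl (2R,3S,4aR,5R,8aS)-3-hydroxy-2-methyl-5-[(5R)-5-(triisopropylsilyloxy)octyl]octahydroquinoline-1(2H)-carboxylate; 28 (E)-oct-2-enoic acid
Product: 29 tert-butyl (2R,3S,4aR,5R,8aS)-2-methyl-3-{[(2E)-oct-2-enoyl]oxy}-5-[(5R)-5-(triisopropylsilyloxy)octyl]octahydroquinoline-1(2H)-carboxylate
Conditions: EDC·HCl, DMAP (0.2 equiv), CH2Cl2, 0 °C → rt
Reagents that add atoms: none
Why: Steglich esterification of the only free hydroxyl; a low DMAP loading and no further base are chosen to limit deconjugation of the activated enoate.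

**Step 18**
Reactants: 29 tert-butyl (2R,3S,4aR,5R,8aS)-2-methyl-3-{[(2E)-oct-2-enoyl]oxy}-5-[(5R)-5-(triisopropylsilyloxy)octyl]octahydroquinoline-1(2H)-carboxylate
Product: 30 tert-butyl (2R,3S,4aR,5R,8aS)-5-[(5R)-5-hydroxyoctyl]-2-methyl-3-{[(2E)-oct-2-enoyl]oxy}octahydroquinoline-1(2H)-carboxylate
Conditions: HF·pyridine, pyridine, THF, 0 °C → rt
Reagents that add atoms: none
Why: Fluoride cleavage of the silyl ether under buffered acidic conditions that affect neither the carbamate nor the enoate.

**Step 19**
Reactants: 30 tert-butyl (2R,3S,4aR,5R,8aS)-5-[(5R)-5-hydroxyoctyl]-2-methyl-3-{[(2E)-oct-2-enoyl]oxy}octahydroquinoline-1(2H)-carboxylate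
Product: 31 (2R,3S,4aR,5R,8aS)-5-[(5R)-5-hydroxyoctyl]-2-methyldecahydroquinolin-3-yl (2E)-oct-2-enoate
Conditions: CF3CO2H/CH2Cl2 (1:5), 0 °C; then cold sat. NaHCO3, MeOH
Reagents that add atoms: none
Why: Acidolysis of the tert-butyl carbamate; the amine stays protonated until a brief cold neutralisation, which limits O→N acyl shift and aza-Michael addition, and the basic methanolic work-up cleaves any trifluoroacetate formed at C5′.

## Compound list

1 | (R)-1,2-epoxypentane | CCC[C@@H]1CO1 | starting material
2 | (R)-oct-7-en-4-ol | CCC[C@@H](O)CCC=C | intermediate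
3 | (R)-triisopropyl(oct-7-en-4-yloxy)silane | CCC[C@@H](O[Si](C(C)C)(C(C)C)C(C)C)CCC=C | intermediate
4 | 9-[(5R)-5-(triisopropylsilyloxy)octyl]-9-borabicyclo[3.3.1]nonane (not isolated) | CCC[C@@H](O[Si](C(C)C)(C(C)C)C(C)C)CCCCB1C2CCCC1CCC2 | intermediate
5 | (R)-5-(triisopropylsilyloxy)octan-1-ol | CCC[C@@H](O[Si](C(C)C)(C(C)C)C(C)C)CCCCO | intermediate
6 | (R)-[(8-bromooctan-4-yl)oxy]triisopropylsilane | CCC[C@@H](O[Si](C(C)C)(C(C)C)C(C)C)CCCCBr | intermediate
7 | glutaric anhydride | O=C1CCCC(=O)O1 | starting material
8 | [(5R)-5-(triisopropylsilyloxy)octyl]magnesium bromide (not isolated) | CCC[C@@H](O[Si](C(C)C)(C(C)C)C(C)C)CCCC[Mg]Br | intermediate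
9 | (R)-5-oxo-10-(triisopropylsilyloxy)tridecanoic acid | CCC[C@@H](O[Si](C(C)C)(C(C)C)C(C)C)CCCCC(=O)CCCC(=O)O | intermediate
10 | S-ethyl (R)-5-oxo-10-(triisopropylsilyloxy)tridecanethioate | CCC[C@@H](O[Si](C(C)C)(C(C)C)C(C)C)CCCCC(=O)CCCC(=O)SCC | intermediate
11 | Boc-D-alaninol, tert-butyl N-[(2R)-1-hydroxypropan-2-yl]carbamate | C[C@@H](NC(=O)OC(C)(C)C)CO | starting material
12 | Boc-D-alaninal, tert-butyl N-[(2R)-1-oxopropan-2-yl]carbamate | C[C@@H](NC(=O)OC(C)(C)C)C=O | intermediate
13 | diisopinocampheylborinate of 14, isopinocampheyl groups from (+)-α-pinene (not isolated) | C[C@@H](NC(=O)OC(C)(C)C)[C@H](CC=C)OB([C@@H]1C[C@@H]2C[C@@H](C2(C)C)[C@H]1C)[C@@H]1C[C@@H]2C[C@@H](C2(C)C)[C@H]1C | intermediate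
14 | tert-butyl N-[(2R,3S)-3-hydroxyhex-5-en-2-yl]carbamate | C[C@@H](NC(=O)OC(C)(C)C)[C@@H](O)CC=C | intermediate
15 | tert-butyl (4R,5S)-5-allyl-2,2,4-trimethyl-1,3-oxazolidine-3-carboxylate | C[C@H]1N(C(=O)OC(C)(C)C)C(C)(C)O[C@H]1CC=C | intermediate
16 | tert-butyl (4R,5S)-2,2,4-trimethyl-5-(1,2,4-trioxolan-3-ylmethyl)-1,3-oxazolidine-3-carboxylate, trioxolane carbon unassigned (not isolated) | C[C@H]1N(C(=O)OC(C)(C)C)C(C)(C)O[C@H]1CC1OCOO1 | intermediate
17 | tert-butyl (4R,5S)-5-(2-hydroxyethyl)-2,2,4-trimethyl-1,3-oxazolidine-3-carboxylate | C[C@H]1N(C(=O)OC(C)(C)C)C(C)(C)O[C@H]1CCO | intermediate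
18 | tert-butyl (4R,5S)-5-(2-iodoethyl)-2,2,4-trimethyl-1,3-oxazolidine-3-carboxylate | C[C@H]1N(C(=O)OC(C)(C)C)C(C)(C)O[C@H]1CCI | intermediate
19 | {2-[(4R,5S)-3-(tert-butoxycarbonyl)-2,2,4-trimethyl-1,3-oxazolidin-5-yl]ethyl}zinc iodide (not isolated) | C[C@H]1N(C(=O)OC(C)(C)C)C(C)(C)O[C@H]1CC[Zn]I | intermediate
20 | tert-butyl (4R,5S)-5-[(12R)-3,7-dioxo-12-(triisopropylsilyloxy)pentadecyl]-2,2,4-trimethyl-1,3-oxazolidine-3-carboxylate | C[C@H]1N(C(=O)OC(C)(C)C)C(C)(C)O[C@H]1CCC(=O)CCCC(=O)CCCC[C@H](O[Si](C(C)C)(C(C)C)C(C)C)CCC | intermediate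
21 | (2R,3S,15R)-2-amino-3-hydroxy-15-(triisopropylsilyloxy)octadecane-6,10-dione, as its trifluoroacetate salt (not isolated) | C[C@@H](N)[C@@H](O)CCC(=O)CCCC(=O)CCCC[C@H](O[Si](C(C)C)(C(C)C)C(C)C)CCC | intermediate
22 | (2R,3S)-2-methyl-6-[(9R)-4-oxo-9-(triisopropylsilyloxy)dodecyl]-2,3,4,5-tetrahydropyridin-3-ol (not isolated) | C[C@H]1N=C(CCCC(=O)CCCC[C@H](O[Si](C(C)C)(C(C)C)C(C)C)CCC)CC[C@@H]1O | intermediate
23 | (2R,3S)-2-methyl-5-[(5R)-5-(triisopropylsilyloxy)octyl]-2,3,4,4a,5,6,7,8-octahydroquinoline-3,5-diol, C4a and C5 unassigned (not isolated) | C[C@H]1N=C2CCCC(O)(CCCC[C@H](O[Si](C(C)C)(C(C)C)C(C)C)CCC)C2C[C@@H]1O | intermediate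
24 | (2R,3S)-2-methyl-5-[(5R)-5-(triisopropylsilyloxy)octyl]-2,3,4,6,7,8-hexahydroquinolin-3-ol | O[C@H]1CC2=C(CCCC[C@H](O[Si](C(C)C)(C(C)C)C(C)C)CCC)CCCC2=N[C@@H]1C | intermediate
25 | (2R,3S,8aS)-2-methyl-5-[(5R)-5-(triisopropylsilyloxy)octyl]-1,2,3,4,6,7,8,8a-octahydroquinolin-3-ol | O[C@H]1CC2=C(CCCC[C@H](O[Si](C(C)C)(C(C)C)C(C)C)CCC)CCC[C@@H]2N[C@@H]1C | intermediate
26 | tert-butyl (2R,3S,8aS)-3-hydroxy-2-methyl-5-[(5R)-5-(triisopropylsilyloxy)octyl]-3,4,6,7,8,8a-hexahydroquinoline-1(2H)-carboxylate | O[C@H]1CC2=C(CCCC[C@H](O[Si](C(C)C)(C(C)C)C(C)C)CCC)CCC[C@@H]2N(C(=O)OC(C)(C)C)[C@@H]1C | intermediate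
27 | tert-butyl (2R,3S,4aR,5R,8aS)-3-hydroxy-2-methyl-5-[(5R)-5-(triisopropylsilyloxy)octyl]octahydroquinoline-1(2H)-carboxylate | O[C@H]1C[C@@H]2[C@H](CCCC[C@H](O[Si](C(C)C)(C(C)C)C(C)C)CCC)CCC[C@@H]2N(C(=O)OC(C)(C)C)[C@@H]1C | intermediate
28 | (E)-oct-2-enoic acid | CCCCC/C=C/C(=O)O | starting material
29 | tert-butyl (2R,3S,4aR,5R,8aS)-2-methyl-3-{[(2E)-oct-2-enoyl]oxy}-5-[(5R)-5-(triisopropylsilyloxy)octyl]octahydroquinoline-1(2H)-carboxylate | CCCCC/C=C/C(=O)O[C@H]1C[C@@H]2[C@H](CCCC[C@H](O[Si](C(C)C)(C(C)C)C(C)C)CCC)CCC[C@@H]2N(C(=O)OC(C)(C)C)[C@@H]1C | intermediate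
30 | tert-butyl (2R,3S,4aR,5R,8aS)-5-[(5R)-5-hydroxyoctyl]-2-methyl-3-{[(2E)-oct-2-enoyl]oxy}octahydroquinoline-1(2H)-carboxylate | CCCCC/C=C/C(=O)O[C@H]1C[C@@H]2[C@H](CCCC[C@H](O)CCC)CCC[C@@H]2N(C(=O)OC(C)(C)C)[C@@H]1C | intermediate
31 | (2R,3S,4aR,5R,8aS)-5-[(5R)-5-hydroxyoctyl]-2-methyldecahydroquinolin-3-yl (2E)-oct-2-enoate | CCCCC/C=C/C(=O)O[C@H]1C[C@@H]2[C@H](CCCC[C@H](O)CCC)CCC[C@@H]2N[C@@H]1C | target

## Step count and risk

Total: 19 steps. Longest linear sequence: 14 steps (steps 1–6, then 12–19). The amino alcohol branch (steps 7–11) has five steps.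

**Step 13 (key step).** Most likely failures:
- the nitrogen of imine 22 closes onto the C5 ketone instead of C4a, giving an air-sensitive bis-enamine;
- the C5-ketone enol attacks C8a in a Mannich closure to a spiro amine;
- the two ketones condense in the wrong sense while the amine is still protonated;
- the C3 hydroxyl is lost from 24 with aromatisation.

All of these compete because ring B closure through an imine-derived enamine is slower than imine formation. The fallback fixes the C4a=C5 alkene by an intramolecular Horner–Wadsworth–Emmons reaction, setting out from 18 and 9. Heating iodide 18 with trimethyl phosphite (Michaelis–Arbuzov) gives tert-butyl (4R,5S)-5-[2-(dimethoxyphosphoryl)ethyl]-2,2,4-trimethyl-1,3-oxazolidine-3-carboxylate F1. Keto acid 9 is cyclodehydrated with Ac2O/NaOAc to the enol lactone 6-[(5R)-5-(triisopropylsilyloxy)octyl]-3,4-dihydro-2H-pyran-2-one F2. The lithium carbanion of F1 (n-BuLi, THF, −78 °C, with a second equivalent of LiN(SiMe3)2) opens F2 at the lactone carbonyl. On warming, the β-keto phosphonate condenses with the released ketone to the enone tert-butyl (4R,5S)-2,2,4-trimethyl-5-({6-oxo-2-[(5R)-5-(triisopropylsilyloxy)octyl]cyclohex-1-en-1-yl}methyl)-1,3-oxazolidine-3-carboxylate F3, in which ring B and the C4a=C5 alkene are already in place. Acid treatment of F3 as in step 13 frees the amine, which condenses with the enone carbonyl and rejoins the route at 24.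

**Step 16.** Most likely failures: the tetrasubstituted alkene is not reduced before the iridium catalyst deactivates, or the alkene migrates within ring B before reduction, so that face control by the hydroxyl is lost; binding of the carbamate carbonyl to the metal may also compete. The fallback sets out from 24 and gives up homogeneous direction: hydrogenation of the whole azadiene over PtO2 in AcOH under pressure. This should add all three hydrogens from the catalyst surface to the face anchored by the C3 hydroxyl, giving (2R,3S,4aR,5R,8aS)-2-methyl-5-[(5R)-5-(triisopropylsilyloxy)octyl]decahydroquinolin-3-ol F4. Treatment with Boc2O as in step 15 returns to the route at 27.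

**Step 14.** Most likely failures: poor facial selectivity at C8a, because the conjugated, nearly flat ring A offers little torsional bias, or partial conjugate reduction. The fallback sets out from 24 and replaces external hydride by internal delivery: Me4NBH(OAc)3 in MeCN/AcOH (Evans–Saksena type). The C3 hydroxyl binds boron and passes hydride to the protonated imine on its own face, which is the face required, returning to the route at 25. This fallback makes no new compound (F0).

**Step 17.** Most likely failures: base-induced deconjugation of the activated enoate to the β,γ-isomer, and slow acylation of a hindered, probably axial hydroxyl. The fallback sets out from 27 and builds the alkene after the ester bond. Acylation with diethylphosphonoacetic acid (EDC·HCl, DMAP) gives tert-butyl (2R,3S,4aR,5R,8aS)-3-{[2-(diethoxyphosphoryl)acetyl]oxy}-2-methyl-5-[(5R)-5-(triisopropylsilyloxy)octyl]octahydroquinoline-1(2H)-carboxylate F5. A Horner–Wadsworth–Emmons reaction with hexanal (LiCl, DBU, MeCN; Masamune–Roush conditions) should then give the (E)-enoate and rejoin the route at 29.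

**Step 8.** Most likely failures: loss of diastereoselectivity if the reagent's facial preference opposes the aldehyde's own bias, and partial epimerisation of the α-amino aldehyde before it is consumed. The fallback sets out from 12 and moves C3 control to a substrate-directed reduction. Unselective addition of allylmagnesium bromide gives tert-butyl N-[(2R)-3-hydroxyhex-5-en-2-yl]carbamate as a C3 mixture F6. Dess–Martin oxidation gives tert-butyl N-[(2R)-3-oxohex-5-en-2-yl]carbamate F7. Reduction with LiAlH(O-t-Bu)3 in EtOH at −78 °C, through the chelate of the carbamate N–H and the ketone, should deliver hydride anti to the methyl and return the anti amino alcohol 14.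

## Further compounds

F1 | step 13 | tert-butyl (4R,5S)-5-[2-(dimethoxyphosphoryl)ethyl]-2,2,4-trimethyl-1,3-oxazolidine-3-carboxylate | C[C@H]1N(C(=O)OC(C)(C)C)C(C)(C)O[C@H]1CCP(=O)(OC)OC
F2 | step 13 | 6-[(5R)-5-(triisopropylsilyloxy)octyl]-3,4-dihydro-2H-pyran-2-one | CCC[C@@H](O[Si](C(C)C)(C(C)C)C(C)C)CCCCC1=CCCC(=O)O1
F3 | step 13 | tert-butyl (4R,5S)-2,2,4-trimethyl-5-({6-oxo-2-[(5R)-5-(triisopropylsilyloxy)octyl]cyclohex-1-en-1-yl}methyl)-1,3-oxazolidine-3-carboxylate | C[C@H]1N(C(=O)OC(C)(C)C)C(C)(C)O[C@H]1CC1=C(CCCC[C@H](O[Si](C(C)C)(C(C)C)C(C)C)CCC)CCCC1=O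
F4 | step 16 | (2R,3S,4aR,5R,8aS)-2-methyl-5-[(5R)-5-(triisopropylsilyloxy)octyl]decahydroquinolin-3-ol | O[C@H]1C[C@@H]2[C@H](CCCC[C@H](O[Si](C(C)C)(C(C)C)C(C)C)CCC)CCC[C@@H]2N[C@@H]1C
F0 | step 14 | none | none
F5 | step 17 | tert-butyl (2R,3S,4aR,5R,8aS)-3-{[2-(diethoxyphosphoryl)acetyl]oxy}-2-methyl-5-[(5R)-5-(triisopropylsilyloxy)octyl]octahydroquinoline-1(2H)-carboxylate | CCOP(=O)(OCC)CC(=O)O[C@H]1C[C@@H]2[C@H](CCCC[C@H](O[Si](C(C)C)(C(C)C)C(C)C)CCC)CCC[C@@H]2N(C(=O)OC(C)(C)C)[C@@H]1C
F6 | step 8 | tert-butyl N-[(2R)-3-hydroxyhex-5-en-2-yl]carbamate, mixture at C3 | C[C@@H](NC(=O)OC(C)(C)C)C(O)CC=C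
F7 | step 8 | tert-butyl N-[(2R)-3-oxohex-5-en-2-yl]carbamate | C[C@@H](NC(=O)OC(C)(C)C)C(=O)CC=C
A1 | alternative 1 | (2R)-3-(benzyloxy)-2-methyl-1-(1-phenylethyl)-2,6,7,8-tetrahydroquinolin-5(1H)-one, auxiliary stereochemistry not shown here or in A2 | C[C@H]1N(C(C)c2ccccc2)C2=C(C=C1OCc1ccccc1)C(=O)CCC2
A2 | alternative 1 | 3-[(1-phenylethyl)amino]cyclohex-2-en-1-one | CC(NC1=CC(=O)CCC1)c1ccccc1
A3 | alternative 1 | (2Z)-2-(benzyloxy)but-2-enal | C/C=C(\OCc1ccccc1)C=O
A4 | alternative 2 | tert-butyl (2R,5R,8aR)-5-[(5R)-5-(tert-butyldimethylsilyloxy)octyl]-8a-hydroxy-2-methyl-3-oxo-3,5,6,7,8,8a-hexahydroquinoline-1(2H)-carboxylate | C[C@H]1N(C(=O)OC(C)(C)C)[C@@]2(O)CCC[C@@H](CCCC[C@H](O[Si](C)(C)C(C)(C)C)CCC)C2=CC1=O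
A5 | alternative 2 | tert-butyl N-[(1R)-1-{(4R)-4-[(5R)-5-(tert-butyldimethylsilyloxy)octyl]-4,5,6,7-tetrahydro-1-benzofuran-2-yl}ethyl]carbamate | C[C@@H](NC(=O)OC(C)(C)C)c1cc2c(o1)CCC[C@H]2CCCC[C@H](O[Si](C)(C)C(C)(C)C)CCC
A6 | alternative 3 | benzyl (2R,3S,4aR,5R,8aS)-3-(benzyloxy)-5-[(5R)-5-(tert-butyldimethylsilyloxy)octyl]-2-methyl-3,4,4a,5,6,8a-hexahydroquinoline-1(2H)-carboxylate | c1ccccc1CO[C@H]1C[C@@H]2[C@H](CCCC[C@H](O[Si](C)(C)C(C)(C)C)CCC)CC=C[C@@H]2N(C(=O)OCc3ccccc3)[C@@H]1C
A7 | alternative 3 | benzyl N-[(1E)-buta-1,3-dien-1-yl]-N-[(2R,3S,5Z,11R)-3-(benzyloxy)-11-(tert-butyldimethylsilyloxy)tetradec-5-en-2-yl]carbamate | C=C/C=C/N(C(=O)OCc1ccccc1)[C@H](C)[C@@H](OCc1ccccc1)C/C=C\CCCC[C@H](O[Si](C)(C)C(C)(C)C)CCC
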